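The guaiane core is cut at C5–C1 and C5–C6. Six seven-ring carbons – C1, C10 (methyl), C9, C8 (oxygen), C7 (isopropyl), C6 – already form the benzene ring of a para-alkylated thymol methyl ether, so only C5 must be inserted. An enantioselective intramolecular Buchner reaction does this in one operation: the carbenoid carbon C5 cyclopropanates the arene C1–C6 bond, closing the cyclopentanone, and electrocyclic opening of the norcaradiene gives the cycloheptatriene with the C5 stereocentre. The precursor is a 1-diazo-4-arylbutan-2-one, three steps from thymol methyl ether. The C4 carbinol then directs hydrogenation (C1, C7); C10, C8 and the epoxide follow by catalyst- and hydroxyl-controlled steps.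

Key step: step 4

Remark: guaiane numbering is used (ring fusion C1/C5, C15 on C4, C14 on C10, isopropyl on C7; α = face of H1). The target is read as the trans-fused 1αH,5βH isomer with 7β-isopropyl, 8β-acyloxy, 10α-hydroxy and a 3α,4α-epoxide. Thymol methyl ether is taken as a commercial starting material.

Step 1
Reactants: 1 thymol methyl ether
Product: 2 4-methoxy-2-methyl-5-(propan-2-yl)benzaldehyde
Conditions: Cl2CHOMe, TiCl4, CH2Cl2, 0 °C; then H2O
Reagents that add atoms: dichloromethyl methyl ether, COC(Cl)Cl; water, O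
Why: Rieche formylation, an electrophilic aromatic substitution that the methoxy group steers to its para position, the ortho site between OMe and Me being sterically blocked.

Step 2
Reactants: 2 4-methoxy-2-methyl-5-(propan-2-yl)benzaldehyde; 3 Meldrum's acid
Product: 6 3-[4-methoxy-2-methyl-5-(propan-2-yl)phenyl]propanoic acid, via arylidene Meldrum's acid 4 (not isolated), via benzyl Meldrum's acid 5 (not isolated)
Conditions: HCO2H–Et3N (5:2), 100 °C; then aq. HCl
Reagents that add atoms: Meldrum's acid 3, CC1(C)OC(=O)CC(=O)O1; water, O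
Why: Domino Knoevenagel condensation, conjugate reduction by formate and hydrolytic decarboxylation in triethylammonium formate is a known one-pot route from aryl aldehydes to 3-arylpropanoic acids.

Step 3
Reactants: 6 3-[4-methoxy-2-methyl-5-(propan-2-yl)phenyl]propanoic acid; 7 trimethylsilyldiazomethane
Product: 9 1-diazo-4-[4-methoxy-2-methyl-5-(propan-2-yl)phenyl]butan-2-one, via acid chloride 8 (not isolated)
Conditions: (COCl)2, DMF (cat.), CH2Cl2, 0 °C to rt, evaporate; then Me3SiCHN2 (2 equiv), THF–MeCN, 0 °C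
Reagents that add atoms: trimethylsilyldiazomethane 7, C[Si](C)(C)C=[N+]=[N-]
Why: Acid chloride formation followed by C-acylation of the silyl diazomethane with loss of Me3SiCl (Arndt–Eistert-type diazoketone synthesis) is standard for 3-arylpropanoic acids.

Step 4
Reactants: 9 1-diazo-4-[4-methoxy-2-methyl-5-(propan-2-yl)phenyl]butan-2-one
Product: 11 (5S)-8-methoxy-15-norguaia-1(10),6,8-trien-4-one (5βH), via norcaradiene 10 (not isolated)
Conditions: Cu(MeCN)4PF6 (5 mol %), (S,S)-tBu-bis(oxazoline), NaB[3,5-(CF3)2C6H3]4, CH2Cl2, 40 °C, slow addition of 9; cold filtration through deactivated silica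
Reagents that add atoms: none
Why: Loss of N2 gives a copper carbenoid whose carbon (C5) adds [2+1] across the arene C1–C6 bond to give norcaradiene 10, and 6π disrotatory electrocyclic opening of that bond gives cycloheptatriene 11 (intramolecular Buchner reaction). The closest known reaction type is the cyclisation of 1-diazo-4-arylbutan-2-ones to 3,8a-dihydroazulen-1(2H)-ones, for which copper–bis(oxazoline) catalysts give enantioenriched products. The five-membered ring closes by cyclopropanation through the three-atom tether (C5 bonds to the ipso carbon C1), and the seven-membered ring is formed by ring expansion of the benzene ring when the cyclopropane bond C1–C6 opens. The only new stereocentre, C5, is set by the C2-symmetric ligand, which decides which arene face the carbenoid attacks; the ligand antipode that gives (5S)-11 is fixed in the first run. The step needs addition to the C1–C6 and not the C1–C10 bond, secured by the ortho methyl group (attack there would create two adjacent quaternary carbons), and cyclopropanation instead of aromatic C–H insertion, which the ketone carbenoid and the methoxy group para to C1 favour. Neutral conditions and a cold, fast work-up protect the doubly activated C5–H.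

Step 5
Reactants: 11 (5S)-8-methoxy-15-norguaia-1(10),6,8-trien-4-one
Product: 13 4α-hydroxy-5βH-guaia-1(10),6-dien-8-one, via trienyl ether carbinol 12 (not isolated)
Conditions: MeLi, CeCl3, THF, −78 °C; aq. NH4Cl; then oxalic acid, THF–H2O, 0 °C
Reagents that add atoms: methyllithium, [Li]C; water, O
Why: The non-basic organocerium reagent adds 1,2 to the enolisable ketone without touching C5–H and from the β face, anti to the C5–C6 bond (4β-Me, 4α-OH), and mild acid then protonates the dienol ether at C9 (kinetic α-protonation) to unveil the C8 ketone with the C1(10) alkene still in place.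

Step 6
Reactants: 13 4α-hydroxy-5βH-guaia-1(10),6-dien-8-one
Product: 14 4α-hydroxy-1αH,5βH,7αH,10αH-guaian-8-one
Conditions: [Ir(cod)(PCy3)(py)]PF6 (10 mol %), H2 (1 atm), CH2Cl2, 0 °C to rt
Reagents that add atoms: none
Why: Hydroxyl-directed hydrogenation, in which the cationic iridium catalyst bound to the 4α-hydroxyl should deliver H2 to the α face of both homoallylic alkenes, setting 1α-H (trans ring fusion), 7α-H (7β-isopropyl) and 10α-H.

Step 7
Reactants: 14 4α-hydroxy-1αH,5βH,7αH,10αH-guaian-8-one
Product: 15 1αH,5βH,7αH,10αH-guai-3-en-8-one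
Conditions: MeO2CNSO2NEt3 (Burgess reagent), toluene, 60 °C
Reagents that add atoms: none
Why: Burgess dehydration is a syn elimination, and since only H3α and the methyl hydrogens are syn to the 4α leaving group (H5 is β), the C4=C5 alkene cannot form and the more substituted endocyclic C3=C4 alkene should be favoured over the exocyclic one.

Step 8
Reactants: 15 1αH,5βH,7αH,10αH-guai-3-en-8-one
Product: 17 1αH,5βH,7αH-guaia-3,9-dien-8-one, via silyl enol ether 16 (not isolated)
Conditions: LiN(iPr)2, Me3SiCl, THF, −78 °C; then Pd(OAc)2, MeCN, rt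
Reagents that add atoms: none
Why: Kinetic deprotonation at the less hindered C9 methylene (not the tertiary C7–H), silylation and Saegusa–Ito oxidation give the C9=C10 enone regiospecifically; the stereocentre lost at C10 is rebuilt in the next step.

Step 9
Reactants: 17 1αH,5βH,7αH-guaia-3,9-dien-8-one
Product: 19 10α-hydroxy-1αH,5βH,7αH-guai-3-en-8-one, via tertiary boronate 18 (not isolated)
Conditions: Cu(MeCN)4PF6 (10 mol %), (R,R)-QuinoxP*, LiOtBu (15 mol %), B2pin2, iPrOH, THF, rt; then NaBO3·4H2O, THF–H2O, rt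
Reagents that add atoms: sodium perborate, [Na+].[Na+].O[B-]1(O)OO[B-](O)(O)OO1
Why: Copper-catalysed conjugate borylation of a β-methyl cyclic enone forms the tertiary boronate under ligand control (the antipode that sends Cu–Bpin to the α face of C10, trans to the C1–C2 bond, is confirmed in a two-run screen), and the C–B bond is then oxidised with retention to the 10α-hydroxyl.

Step 10
Reactants: 19 10α-hydroxy-1αH,5βH,7αH-guai-3-en-8-one
Product: 20 1αH,5βH,7αH-guai-3-ene-8β,10α-diol
Conditions: Me4NBH(OAc)3, MeCN–AcOH, −30 °C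
Reagents that add atoms: none
Why: Evans–Saksena reduction, in which the borohydride bound to the 10α-oxygen delivers hydride intramolecularly to the α face of C8 to give the anti-1,3-diol (8β-OH), the same face that is anti to the 7β-isopropyl group.

Step 11
Reactants: 21 vanillic acid
Product: 23 4-(tert-butyldimethylsilyloxy)-3-methoxybenzoic acid, via bis-silyl vanillate 22 (not isolated)
Conditions: tBuMe2SiCl (2.2 equiv), imidazole, DMF, rt; then AcOH–THF–H2O, rt
Reagents that add atoms: tert-butyldimethylsilyl chloride, CC(C)(C)[Si](C)(C)Cl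
Why: Both acidic hydroxyls are silylated and the labile silyl ester is then hydrolysed selectively by mild aqueous acid, leaving the aryl silyl ether.

Step 12
Reactants: 20 1αH,5βH,7αH-guai-3-ene-8β,10α-diol; 23 4-(tert-butyldimethylsilyloxy)-3-methoxybenzoic acid
Product: 25 10α-hydroxy-1αH,5βH,7αH-guai-3-en-8β-yl 4-(tert-butyldimethylsilyloxy)-3-methoxybenzoate, via mixed anhydride 24 (not isolated)
Conditions: 2,4,6-Cl3C6H2COCl, Et3N, THF, rt; then 20, DMAP, toluene, 40 °C
Reagents that add atoms: none
Why: Yamaguchi esterification, in which DMAP is acylated at the less hindered vanilloyl carbonyl of the mixed anhydride and only the secondary 8β-hydroxyl reacts, the tertiary 10-hydroxyl being inert.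

Step 13
Reactants: 25 10α-hydroxy-1αH,5βH,7αH-guai-3-en-8β-yl 4-(tert-butyldimethylsilyloxy)-3-methoxybenzoate
Product: 26 3α,4α-epoxy-10α-hydroxy-1αH,5βH,7αH-guaian-8β-yl 4-(tert-butyldimethylsilyloxy)-3-methoxybenzoate
Conditions: VO(acac)2 (5 mol %), tBuOOH, CH2Cl2, 0 °C to rt
Reagents that add atoms: tert-butyl hydroperoxide, CC(C)(C)OO
Why: Vanadium-catalysed hydroxyl-directed epoxidation of a bishomoallylic tertiary alcohol, in which the equatorial 10α-hydroxyl (gauche to C2, on the side of H1) should deliver the peroxide to the α face of C3=C4, the β face being screened in addition by the axial C10 methyl group.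

Step 14
Reactants: 26 3α,4α-epoxy-10α-hydroxy-1αH,5βH,7αH-guaian-8β-yl 4-(tert-butyldimethylsilyloxy)-3-methoxybenzoate
Product: 27 3α,4α-epoxy-10α-hydroxy-1αH,5βH,7αH-guaian-8β-yl 4-hydroxy-3-methoxybenzoate (target)
Conditions: Bu4NF, AcOH, THF, 0 °C
Reagents that add atoms: none
Why: Fluoride cleaves the aryl silyl ether selectively, and the acetic acid buffer keeps the phenoxide from attacking the ester or the epoxide.

Compound list
1 | thymol methyl ether, 1-methoxy-5-methyl-2-(propan-2-yl)benzene | COc1cc(C)ccc1C(C)C | starting material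
2 | 4-methoxy-2-methyl-5-(propan-2-yl)benzaldehyde | COc1cc(C)c(C=O)cc1C(C)C | intermediate
3 | Meldrum's acid, 2,2-dimethyl-1,3-dioxane-4,6-dione | CC1(C)OC(=O)CC(=O)O1 | starting material
4 | arylidene Meldrum's acid, 5-{[4-methoxy-2-methyl-5-(propan-2-yl)phenyl]methylidene}-2,2-dimethyl-1,3-dioxane-4,6-dione | COc1cc(C)c(C=C2C(=O)OC(C)(C)OC2=O)cc1C(C)C | intermediate
5 | benzyl Meldrum's acid, 5-{[4-methoxy-2-methyl-5-(propan-2-yl)phenyl]methyl}-2,2-dimethyl-1,3-dioxane-4,6-dione | COc1cc(C)c(CC2C(=O)OC(C)(C)OC2=O)cc1C(C)C | intermediate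
6 | 3-[4-methoxy-2-methyl-5-(propan-2-yl)phenyl]propanoic acid | COc1cc(C)c(CCC(=O)O)cc1C(C)C | intermediate
7 | trimethylsilyldiazomethane | C[Si](C)(C)C=[N+]=[N-] | starting material
8 | 3-[4-methoxy-2-methyl-5-(propan-2-yl)phenyl]propanoyl chloride | COc1cc(C)c(CCC(=O)Cl)cc1C(C)C | intermediate
9 | 1-diazo-4-[4-methoxy-2-methyl-5-(propan-2-yl)phenyl]butan-2-one | COc1cc(C)c(CCC(=O)C=[N+]=[N-])cc1C(C)C | intermediate
10 | norcaradiene: cyclopropane C1–C5–C6, diene C7=C8/C9=C10, C4 ketone, 5βH | O=C1CC[C@]23C(C)=CC(OC)=C(C(C)C)[C@H]2[C@H]13 | intermediate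
11 | (5S)-8-methoxy-15-norguaia-1(10),6,8-trien-4-one (5βH) | O=C1CCC2=C(C)C=C(OC)C(C(C)C)=C[C@H]12 | intermediate
12 | 8-methoxy-5βH-guaia-1(10),6,8-trien-4α-ol (4β-methyl) | C[C@@]1(O)CCC2=C(C)C=C(OC)C(C(C)C)=C[C@H]12 | intermediate
13 | 4α-hydroxy-5βH-guaia-1(10),6-dien-8-one | C[C@@]1(O)CCC2=C(C)CC(=O)C(C(C)C)=C[C@H]12 | intermediate
14 | 4α-hydroxy-1αH,5βH,7αH,10αH-guaian-8-one | C[C@@]1(O)CC[C@H]2[C@@H](C)CC(=O)[C@@H](C(C)C)C[C@H]12 | intermediate
15 | 1αH,5βH,7αH,10αH-guai-3-en-8-one | CC1=CC[C@H]2[C@@H](C)CC(=O)[C@@H](C(C)C)C[C@H]12 | intermediate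
16 | 8-(trimethylsilyloxy)-1αH,5βH,7αH,10αH-guaia-3,8-diene | CC1=CC[C@H]2[C@@H](C)C=C(O[Si](C)(C)C)[C@@H](C(C)C)C[C@H]12 | intermediate
17 | 1αH,5βH,7αH-guaia-3,9-dien-8-one | CC1=CC[C@H]2C(C)=CC(=O)[C@@H](C(C)C)C[C@H]12 | intermediate
18 | 10α-(4,4,5,5-tetramethyl-1,3,2-dioxaborolan-2-yl)-1αH,5βH,7αH-guai-3-en-8-one | CC1=CC[C@H]2[C@](C)(B3OC(C)(C)C(C)(C)O3)CC(=O)[C@@H](C(C)C)C[C@H]12 | intermediate
19 | 10α-hydroxy-1αH,5βH,7αH-guai-3-en-8-one | CC1=CC[C@H]2[C@](C)(O)CC(=O)[C@@H](C(C)C)C[C@H]12 | intermediate
20 | 1αH,5βH,7αH-guai-3-ene-8β,10α-diol | CC1=CC[C@H]2[C@](C)(O)C[C@@H](O)[C@@H](C(C)C)C[C@H]12 | intermediate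
21 | vanillic acid | COc1cc(C(=O)O)ccc1O | starting material
22 | tert-butyldimethylsilyl 4-(tert-butyldimethylsilyloxy)-3-methoxybenzoate | COc1cc(C(=O)O[Si](C)(C)C(C)(C)C)ccc1O[Si](C)(C)C(C)(C)C | intermediate
23 | 4-(tert-butyldimethylsilyloxy)-3-methoxybenzoic acid | COc1cc(C(=O)O)ccc1O[Si](C)(C)C(C)(C)C | intermediate
24 | 4-(tert-butyldimethylsilyloxy)-3-methoxybenzoic 2,4,6-trichlorobenzoic anhydride | COc1cc(C(=O)OC(=O)c2c(Cl)cc(Cl)cc2Cl)ccc1O[Si](C)(C)C(C)(C)C | intermediate
25 | 10α-hydroxy-1αH,5βH,7αH-guai-3-en-8β-yl 4-(tert-butyldimethylsilyloxy)-3-methoxybenzoate | COc1cc(C(=O)O[C@@H]2C[C@@](C)(O)[C@@H]3CC=C(C)[C@H]3C[C@@H]2C(C)C)ccc1O[Si](C)(C)C(C)(C)C | intermediate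
26 | 3α,4α-epoxy-10α-hydroxy-1αH,5βH,7αH-guaian-8β-yl 4-(tert-butyldimethylsilyloxy)-3-methoxybenzoate | COc1cc(C(=O)O[C@@H]2C[C@@](C)(O)[C@@H]3C[C@H]4O[C@@]4(C)[C@H]3C[C@@H]2C(C)C)ccc1O[Si](C)(C)C(C)(C)C | intermediate
27 | 3α,4α-epoxy-10α-hydroxy-1αH,5βH,7αH-guaian-8β-yl 4-hydroxy-3-methoxybenzoate | COc1cc(C(=O)O[C@@H]2C[C@@](C)(O)[C@@H]3C[C@H]4O[C@@]4(C)[C@H]3C[C@@H]2C(C)C)ccc1O | target

Total step count: 14. Longest linear sequence: 13 steps (steps 1–10 and 12–14, from thymol methyl ether); step 11 prepares the acid fragment.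

Steps most likely to fail

Step 4. The copper–bis(oxazoline) carbenoid may discriminate the arene faces poorly on this hindered, electron-rich ring, aromatic C–H insertion at C6 may compete, or the C5 centre may erode before it is locked. The fallback sets out from 9 and comes back at 14. It gives up catalyst control: 9 is decomposed with achiral Rh2(OAc)4 (CH2Cl2, 40 °C), the most dependable catalyst for this arene cyclopropanation, to give 11 as the racemate, that is together with (5R)-8-methoxy-15-norguaia-1(10),6,8-trien-4-one F2, formed through the mirror-image norcaradiene F1. Steps 5 and 6 are run on the racemate, the mirror-image series passing through the trienyl ether carbinol ent-12 F3 and the hydroxy dienone ent-13 F4 to the saturated hydroxy ketone ent-14 F5. The configurationally stable racemic hydroxy ketone is then resolved by preparative supercritical-fluid chromatography on an amylose tris(3,5-dimethylphenylcarbamate) phase, and 14 goes on into step 7.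

Step 9. Delivery of the bulky Cu–Bpin unit to the γ-branched, fully substituted β-carbon may be sluggish or may not follow the ligand, giving poor facial selectivity at C10. The fallback sets out from 17 and comes back at 19. It replaces the catalyst-controlled borylation by a substrate-controlled Weitz–Scheffer epoxidation with the small hydroperoxide anion (H2O2, NaOH, MeOH, 0 °C), which should attack C10 trans to the C1–C2 bond and give 9α,10α-epoxy-1αH,5βH,7αH-guai-3-en-8-one F6. SmI2 (THF–MeOH, −78 °C) then cleaves the Cα–O bond reductively to give the β-hydroxy ketone 19.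

Step 13. The vanadium alkoxide of the hindered tertiary alcohol may fail to reach the alkene, so that the reaction stalls or undirected attack on the β face (anti to the C5–C6 bond) takes over. The fallback sets out from 25 and comes back at 26. It turns that β preference to use: NBS in THF–H2O (0 °C) should form the bromonium ion on the β face, and water opens it anti at the tertiary C4 to give 3β-bromo-4α,10α-dihydroxy-1αH,5βH,7αH-guaian-8β-yl 4-(tert-butyldimethylsilyloxy)-3-methoxybenzoate F7. DBU (toluene, rt) then closes the ring with inversion at C3 to the 3α,4α-epoxide 26.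

Further compounds
F1 | step 4 | mirror-image norcaradiene (ent-10) | O=C1CC[C@@]23C(C)=CC(OC)=C(C(C)C)[C@@H]2[C@@H]13
F2 | step 4 | (5R)-8-methoxy-15-norguaia-1(10),6,8-trien-4-one (ent-11) | O=C1CCC2=C(C)C=C(OC)C(C(C)C)=C[C@@H]12
F3 | step 4 | trienyl ether carbinol ent-12 | C[C@]1(O)CCC2=C(C)C=C(OC)C(C(C)C)=C[C@@H]12
F4 | step 4 | hydroxy dienone ent-13 | C[C@]1(O)CCC2=C(C)CC(=O)C(C(C)C)=C[C@@H]12
F5 | step 4 | saturated hydroxy ketone ent-14 | C[C@]1(O)CC[C@@H]2[C@H](C)CC(=O)[C@H](C(C)C)C[C@@H]12
F6 | step 9 | 9α,10α-epoxy-1αH,5βH,7αH-guai-3-en-8-one | CC1=CC[C@H]2[C@]3(C)O[C@@H]3C(=O)[C@@H](C(C)C)C[C@H]12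
F7 | step 13 | 3β-bromo-4α,10α-dihydroxy-1αH,5βH,7αH-guaian-8β-yl 4-(tert-butyldimethylsilyloxy)-3-methoxybenzoate | COc1cc(C(=O)O[C@@H]2C[C@@](C)(O)[C@@H]3C[C@H](Br)[C@@](C)(O)[C@H]3C[C@@H]2C(C)C)ccc1O[Si](C)(C)C(C)(C)C
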